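Time is the first thing to watch here, because the flask asked about is the gamma run itself, and its target reads 31.7 % at 15.0 h and 34.6 % at 144 h, against a scatter of 1 percentage point.

| flask | solid substrate | enzyme | remark | time |
|---|---|---|---|---|
| gamma | 0.19 M | 0.0035 mol% | the very flask that is asked about, followed so far |  |
| alpha | 0.19 M | 0.0023 mol% | run made earlier |  |
| flask | 0.19 M | 0.0035 mol% |  | 8.0 d |

| run | time / h | target / % |
|---|---|---|
| gamma | 15.0 | 31.7 |
| gamma | 40.0 | 33.3 |
| gamma | 72.0 | 32.5 |
| gamma | 120 | 34.0 |
| gamma | 144 | 34.6 |
| alpha | 0.833 | 4.4 |
| alpha | 1.50 | 9.4 |
| alpha | 3.00 | 17.3 |
| alpha | 6.00 | 27.7 |
| alpha | 10.0 | 32.7 |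

(readings scatter by 1 percentage point)

- given per volume of solution although it is solid: solid substrate
- target that was removed still counts
- what was read earlier has a scatter of 1 percentage point, one standard deviation
- what may be going on: target + enzyme <-> isomer of the product + enzyme; enzyme + target -> spent catalyst; solid substrate <-> starting material; starting material + enzyme -> target + enzyme
- at the start none of the solid substrate is in solution
- additions bring no volume worth counting

- elm: change nothing and wait 2.5 d more
- maple: at 8.0 d take out 90 % of the target then present, then wait 2.5 d
- ash: at 8.0 d add enzyme, 100 % of the amount charged, then wait 2.5 d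

- target, in percent of the solid substrate first charged, at 8.0 d
- the remedy with the largest gain of target, or "none" below 2 percentage points (elm / maple / ash / none)
- target present, with what was taken out counted in, in percent of the solid substrate first charged, after elm
- target present, with what was taken out counted in, in percent of the solid substrate first charged, after ash

I solve two extreme flasks in my head. In the first the enzyme stays alive, the solid substrate is used up, and target stands in equilibrium with the isomer of the product (thermodynamic control), so the stop is a share of the charge, and maple refills target while ash adds nothing. In the second the enzyme is lost as target builds up (catalyst deactivation) with solid substrate still waiting, so I take the stop as a concentration, and maple adds nothing while ash restarts the flask. I therefore carry the stall concentration, the [target] at which the flask stands still, taken from the last reading of the gamma run and so carrying its scatter: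

[target]stall = 34.6 % × 0.19 M = 65.7 mM

Both runs hold the same charge of solid substrate, so they cannot show directly whether the stop is a share or a concentration, but the alpha run gives a crossing time. In the first extreme target takes a fixed share of the flow, so the whole charge is used when the early line of the alpha run reaches the stop:

early slope = (17.3 % − 4.4 %) / (3.00 h − 0.833 h) = 0.0595 h⁻¹

t× = 34.6 % / slope = 5.81 h

Yet the alpha run reads 27.7 % at 6.00 h, below the stop of the gamma run, and then climbs at 0.0125 h⁻¹, slower than on its early line, so I place the real flask nearer the second extreme: about 34.6 % now, a flat elm, and ash as the remedy to try.

The forecast agrees on the level, with 34.5 % now and 35 % after elm, but parts from my reckoning on the remedy, naming maple and giving 35.5 % after ash: “Removing target lets the isomer refill it, if the enzyme survives, so maple wins.”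

The flask gives 33.6 % at 8.0 d, and the best remedy is ash, which reaches 46.3 % against 33.6 % after elm, while maple gains 0 points.

    target + enzyme ⇌ isomer of the product + enzyme, rate k1*[enzyme]*[target] forward; the back reaction follows from the equilibrium constant (K = 1.30, k = 1500 M⁻¹ min⁻¹)
    enzyme + target → spent catalyst (k = 0.210 M⁻¹ min⁻¹)
    solid substrate ⇌ starting material, rate k3*(cs3 - [starting material]) while solid is left; crystals form when [starting material] > cs3 (solubility = 15.0 mM, k = 0.0170 min⁻¹)
    starting material + enzyme → target + enzyme, rate k4*[starting material]*[enzyme]/(1 + ([starting material]/Km4) + ([starting material]/Ksi4)^2) (5.10 mM, 46.0 mM, k = 79000 M⁻¹ min⁻¹)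

At 19.2 h this flask holds 0 % of the catalyst charged as enzyme, while 42.4 % of the charge is still solid. On the neighbour charged with 0.11 M of solid substrate at the same loading of enzyme, the stall concentration gives 59.7 % of its charge, whereas a fixed share stays at 34.6 %. That neighbour stands at 53.4 %, which is 58.7 mM of target.

The data were computed with made-up constants.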